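## Retrosynthetic overview

Avarane numbering is used: ring A = C1–C2–C3–C4–C5–C10, with the exocyclic methylene C11 on C4; ring B = C5–C6–C7–C8–C9–C10; C15 = benzylic CH2.

1. Target 21 ⇐ bis-MOM ether 20; the last step only unmasks the catechol.
2. Ring A of 20 is cut at C4–C5 and at C10–H, giving the monocyclic enyne 18. Its ring B holds a tetrasubstituted C5=C10 double bond (methyl on C5; on C10 the C1–C2–C3 tether ending in the C4≡C11 alkyne) beside the quaternary C9. This alkene, open at C5 and blocked at C10, is the feature that lets a C4 vinyl radical close ring A at C5 and leave a C10 radical that takes hydrogen trans to the C5 methyl.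
3. 18 ⇐ enol triflate 14 + alkylzinc 16 (C1–C10 bond, Negishi coupling); 14 ⇐ ketone 10 by C5 methylation and triflation, enolisation being possible only toward C5.
4. 10 ⇐ silyl enol ether 8 + benzyl bromide 5, a convergent alkylation that creates the quaternary C9 next to C8; C8 comes from catalytic asymmetric methyl addition to enone 6; 5 ⇐ aldehyde 1.
5. Ring order: the arene and ring B enter as rings of purchased materials; ring A is the only ring closed, and it is closed last (step 11).

Key step: step 11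

Assumption: in step 5 the enantiomer of the chiral ligand is the one that delivers methyl to the face of C3 of 6 giving the (S)-configured enolate; this sense of induction must be confirmed, and all later stereocenters are relayed from this one.

## Route

Step 1
Reactants: 1 5-bromo-2,3-dihydroxybenzaldehyde
Product: 2 5-bromo-2,3-bis(methoxymethoxy)benzaldehyde
Conditions: MOMCl, iPr2NEt, DMF, 0 °C → rt
Reagents that add atoms: chloromethyl methyl ether, COCCl
Why: Williamson-type O-alkylation of both phenols; the MOM acetals should survive the later bases, the palladium steps and the radical step.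

Step 2
Reactants: 2 5-bromo-2,3-bis(methoxymethoxy)benzaldehyde
Product: 3 methyl 3-formyl-4,5-bis(methoxymethoxy)benzoate
Conditions: CO (1 atm), MeOH, Pd(OAc)2 (cat.), Xantphos, Et3N, DMF, 80 °C
Reagents that add atoms: carbon monoxide, [C-]#[O+]; methanol, CO
Why: palladium-catalysed methoxycarbonylation of the aryl bromide, to which the aldehyde and the acetals are inert.

Step 3
Reactants: 3 methyl 3-formyl-4,5-bis(methoxymethoxy)benzoate
Product: 4 methyl 3-(hydroxymethyl)-4,5-bis(methoxymethoxy)benzoate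
Conditions: NaBH4, MeOH/THF, 0 °C
Reagents that add atoms: none
Why: borohydride reduction is chemoselective for the aldehyde over the aryl ester.

Step 4
Reactants: 4 methyl 3-(hydroxymethyl)-4,5-bis(methoxymethoxy)benzoate
Product: 5 methyl 3-(bromomethyl)-4,5-bis(methoxymethoxy)benzoate
Conditions: CBr4, PPh3, CH2Cl2, 0 °C
Reagents that add atoms: carbon tetrabromide, BrC(Br)(Br)Br
Why: Appel bromination converts the benzylic alcohol under neutral conditions that leave the acetals intact.

Step 5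
Reactants: 6 2-methylcyclohex-2-en-1-one
Product: 8 (S)-[(2,3-dimethylcyclohex-1-en-1-yl)oxy]trimethylsilane, via bromomagnesium enolate 7 (not isolated)
Conditions: MeMgBr, CuBr·SMe2 (5 mol %), chiral TADDOL-derived phosphine–phosphite ligand (6 mol %), 2-MeTHF, −78 °C; then TMSCl, Et3N, −78 °C → rt
Reagents that add atoms: methylmagnesium bromide, C[Mg]Br; chlorotrimethylsilane, C[Si](C)(C)Cl
Why: copper-catalysed asymmetric conjugate addition of the Grignard reagent sets C8 (S) by ligand control, and O-silylation fixes the regiodefined tetrasubstituted enolate.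

Step 6
Reactants: 8 (S)-[(2,3-dimethylcyclohex-1-en-1-yl)oxy]trimethylsilane; 5 methyl 3-(bromomethyl)-4,5-bis(methoxymethoxy)benzoate
Product: 10 methyl 3-{[(1R,2S)-1,2-dimethyl-6-oxocyclohexyl]methyl}-4,5-bis(methoxymethoxy)benzoate, via lithium dimethylcyclohexenolate 9 (not isolated)
Conditions: MeLi (1.0 equiv), THF, 0 °C → rt; then DMPU, 5, −78 → −20 °C
Reagents that add atoms: none
Why: Si–O cleavage by MeLi releases the regiodefined lithium enolate, and its SN2 alkylation joins the two fragments at quaternary C9; the bromide should approach anti to the pseudoaxial C8 methyl (A(1,2) strain), placing the benzyl group trans to it.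

Step 7
Reactants: 10 methyl 3-{[(1R,2S)-1,2-dimethyl-6-oxocyclohexyl]methyl}-4,5-bis(methoxymethoxy)benzoate
Product: 12 methyl 3-{[(1R,2S)-1,2,5-trimethyl-6-oxocyclohexyl]methyl}-4,5-bis(methoxymethoxy)benzoate (mixture of epimers at the new methyl-bearing carbon), via kinetic lithium enolate 11 (not isolated)
Conditions: LDA, THF, −78 °C; MeI, −78 → −20 °C
Reagents that add atoms: iodomethane, CI
Why: enolate alkylation at the only enolisable α-carbon (C5) installs the C5 methyl; the new stereocenter is of no consequence because it becomes sp2 in step 8.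

Step 8
Reactants: 12 methyl 3-{[(1R,2S)-1,2,5-trimethyl-6-oxocyclohexyl]methyl}-4,5-bis(methoxymethoxy)benzoate
Product: 14 (5S,6R)-6-{[2,3-bis(methoxymethoxy)-5-(methoxycarbonyl)phenyl]methyl}-2,5,6-trimethylcyclohex-1-en-1-yl trifluoromethanesulfonate, via potassium enolate 13 (not isolated)
Conditions: KHMDS, THF, −78 → 0 °C; PhNTf2, −78 °C → rt
Reagents that add atoms: N-phenylbis(trifluoromethanesulfonimide), O=S(=O)(N(c1ccccc1)S(=O)(=O)C(F)(F)F)C(F)(F)F
Why: enolate O-triflation; because C9 is quaternary the enolate can form only toward C5, so the tetrasubstituted C5=C10 enol triflate should arise regiospecifically.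

Step 9
Reactants: 14 (5S,6R)-6-{[2,3-bis(methoxymethoxy)-5-(methoxycarbonyl)phenyl]methyl}-2,5,6-trimethylcyclohex-1-en-1-yl trifluoromethanesulfonate; 15 (5-iodopent-1-yn-1-yl)trimethylsilane
Product: 17 methyl 3-({(1R,6S)-1,3,6-trimethyl-2-[5-(trimethylsilyl)pent-4-yn-1-yl]cyclohex-2-en-1-yl}methyl)-4,5-bis(methoxymethoxy)benzoate, via alkylzinc iodide 16 (not isolated)
Conditions: 15, Zn dust, LiCl, THF, 40 °C; then 14, Pd(OAc)2 (5 mol %), SPhos, THF/NMP, 60 °C
Reagents that add atoms: none
Why: Negishi sp3–sp2 coupling of a functionalised alkylzinc with a hindered cyclohexenyl triflate, a pairing that tolerates the ester and for which bulky biarylphosphines are known to suppress β-hydride elimination.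

Step 10
Reactants: 17 methyl 3-({(1R,6S)-1,3,6-trimethyl-2-[5-(trimethylsilyl)pent-4-yn-1-yl]cyclohex-2-en-1-yl}methyl)-4,5-bis(methoxymethoxy)benzoate
Product: 18 methyl 3-{[(1R,6S)-1,3,6-trimethyl-2-(pent-4-yn-1-yl)cyclohex-2-en-1-yl]methyl}-4,5-bis(methoxymethoxy)benzoate
Conditions: K2CO3, MeOH, rt
Reagents that add atoms: none
Why: methoxide-mediated protodesilylation of the alkynylsilane, with the acetals and the methyl ester unchanged.

Step 11
Reactants: 18 methyl 3-{[(1R,6S)-1,3,6-trimethyl-2-(pent-4-yn-1-yl)cyclohex-2-en-1-yl]methyl}-4,5-bis(methoxymethoxy)benzoate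
Product: 20 methyl 3-{[(1R,2S,4aS,8aS)-1,2,4a-trimethyl-5-methylidenedecahydronaphthalen-1-yl]methyl}-4,5-bis(methoxymethoxy)benzoate, via vinylstannane 19 (not isolated)
Conditions: Bu3SnH (1.3 equiv) and AIBN in PhH added over 8 h to 18 (0.005 M) in PhH, 80 °C; then TsOH·H2O, CH2Cl2, 0 °C
Reagents that add atoms: none
Why: Bu3Sn• adds reversibly to the terminal alkyne carbon C11, the resulting σ-vinyl radical at C4 attacks C5 of the tetrasubstituted C5=C10 alkene, the tertiary C10 radical takes hydrogen from Bu3SnH, and the vinylstannane 19 is protodestannylated by acid through a β-stannyl cation to the exocyclic methylene. The closest known reaction type is the stannyl-radical-mediated enyne (vinyl radical) cyclization, including the homoallyl–cyclopropylcarbinyl radical rearrangement that turns 5-exo into 6-endo products at low stannane concentration. Ring A is closed in the 6-endo-trig mode (C4 to C5); a radical formed by 5-exo attack at C10 would carry a spiro quaternary carbon beside quaternary C9 and is expected to ring-expand to the same C10 radical. C5 is controlled by C9: in the reactive half-chair of ring B the C9 methyl is pseudoaxial on the β-face (C8 methyl equatorial, C15 pseudoequatorial), so the tether should cross the α-face and the C5 methyl should end β, cis to the C9 methyl. C10 is controlled by the two β-axial methyl groups at C5 and C9, which should leave the α-face for axial hydrogen delivery and so give the trans ring fusion. The step needs regioselectivity (C5 over C10), secured by the neopentyl position of C10 and slow stannane addition, and ring closure before reduction of the vinyl radical, secured by high dilution.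

Step 12
Reactants: 20 methyl 3-{[(1R,2S,4aS,8aS)-1,2,4a-trimethyl-5-methylidenedecahydronaphthalen-1-yl]methyl}-4,5-bis(methoxymethoxy)benzoate
Product: 21 dictyoceratin A, methyl 3-{[(1R,2S,4aS,8aS)-1,2,4a-trimethyl-5-methylidenedecahydronaphthalen-1-yl]methyl}-4,5-dihydroxybenzoate
Conditions: ZnBr2, n-PrSH, CH2Cl2, 0 °C, 15 min
Reagents that add atoms: none
Why: Lewis-acid-assisted transfer of the methoxymethyl groups to the thiol frees the catechol quickly at low temperature, conditions under which the exocyclic alkene and the ester should not react.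

## Compound list

1 | 5-bromo-2,3-dihydroxybenzaldehyde | O=Cc1cc(Br)cc(O)c1O | starting material
2 | 5-bromo-2,3-bis(methoxymethoxy)benzaldehyde | O=Cc1cc(Br)cc(OCOC)c1OCOC | intermediate
3 | methyl 3-formyl-4,5-bis(methoxymethoxy)benzoate | O=Cc1cc(C(=O)OC)cc(OCOC)c1OCOC | intermediate
4 | methyl 3-(hydroxymethyl)-4,5-bis(methoxymethoxy)benzoate | OCc1cc(C(=O)OC)cc(OCOC)c1OCOC | intermediate
5 | methyl 3-(bromomethyl)-4,5-bis(methoxymethoxy)benzoate | BrCc1cc(C(=O)OC)cc(OCOC)c1OCOC | intermediate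
6 | 2-methylcyclohex-2-en-1-one | CC1=CCCCC1=O | starting material
7 | bromomagnesium (S)-2,3-dimethylcyclohex-1-en-1-olate | CC1=C(O[Mg]Br)CCC[C@@H]1C | intermediate
8 | (S)-[(2,3-dimethylcyclohex-1-en-1-yl)oxy]trimethylsilane | CC1=C(O[Si](C)(C)C)CCC[C@@H]1C | intermediate
9 | lithium (S)-2,3-dimethylcyclohex-1-en-1-olate | [Li+].CC1=C([O-])CCC[C@@H]1C | intermediate
10 | methyl 3-{[(1R,2S)-1,2-dimethyl-6-oxocyclohexyl]methyl}-4,5-bis(methoxymethoxy)benzoate | O=C1[C@](C)(Cc2cc(C(=O)OC)cc(OCOC)c2OCOC)[C@@H](C)CCC1 | intermediate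
11 | lithium (5S,6R)-6-{[2,3-bis(methoxymethoxy)-5-(methoxycarbonyl)phenyl]methyl}-5,6-dimethylcyclohex-1-en-1-olate | [Li+].[O-]C=1[C@](C)(Cc2cc(C(=O)OC)cc(OCOC)c2OCOC)[C@@H](C)CCC=1 | intermediate
12 | methyl 3-{[(1R,2S)-1,2,5-trimethyl-6-oxocyclohexyl]methyl}-4,5-bis(methoxymethoxy)benzoate (both epimers at the ring carbon bearing the new methyl) | O=C1[C@](C)(Cc2cc(C(=O)OC)cc(OCOC)c2OCOC)[C@@H](C)CCC1C | intermediate
13 | potassium (5S,6R)-6-{[2,3-bis(methoxymethoxy)-5-(methoxycarbonyl)phenyl]methyl}-2,5,6-trimethylcyclohex-1-en-1-olate | [K+].[O-]C=1[C@](C)(Cc2cc(C(=O)OC)cc(OCOC)c2OCOC)[C@@H](C)CCC=1C | intermediate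
14 | (5S,6R)-6-{[2,3-bis(methoxymethoxy)-5-(methoxycarbonyl)phenyl]methyl}-2,5,6-trimethylcyclohex-1-en-1-yl trifluoromethanesulfonate | CC1=C(OS(=O)(=O)C(F)(F)F)[C@](C)(Cc2cc(C(=O)OC)cc(OCOC)c2OCOC)[C@@H](C)CC1 | intermediate
15 | (5-iodopent-1-yn-1-yl)trimethylsilane | C[Si](C)(C)C#CCCCI | starting material
16 | [5-(trimethylsilyl)pent-4-yn-1-yl]zinc iodide | C[Si](C)(C)C#CCCC[Zn]I | intermediate
17 | methyl 3-({(1R,6S)-1,3,6-trimethyl-2-[5-(trimethylsilyl)pent-4-yn-1-yl]cyclohex-2-en-1-yl}methyl)-4,5-bis(methoxymethoxy)benzoate | CC1=C(CCCC#C[Si](C)(C)C)[C@](C)(Cc2cc(C(=O)OC)cc(OCOC)c2OCOC)[C@@H](C)CC1 | intermediate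
18 | methyl 3-{[(1R,6S)-1,3,6-trimethyl-2-(pent-4-yn-1-yl)cyclohex-2-en-1-yl]methyl}-4,5-bis(methoxymethoxy)benzoate | CC1=C(CCCC#C)[C@](C)(Cc2cc(C(=O)OC)cc(OCOC)c2OCOC)[C@@H](C)CC1 | intermediate
19 | methyl 3-({(1R,2S,4aS,8aS)-1,2,4a-trimethyl-5-[(tributylstannyl)methylidene]decahydronaphthalen-1-yl}methyl)-4,5-bis(methoxymethoxy)benzoate (alkene geometry not defined) | CCCC[Sn](CCCC)(CCCC)C=C1CCC[C@H]2[C@](C)(Cc3cc(C(=O)OC)cc(OCOC)c3OCOC)[C@@H](C)CC[C@]12C | intermediate
20 | methyl 3-{[(1R,2S,4aS,8aS)-1,2,4a-trimethyl-5-methylidenedecahydronaphthalen-1-yl]methyl}-4,5-bis(methoxymethoxy)benzoate | C=C1CCC[C@H]2[C@](C)(Cc3cc(C(=O)OC)cc(OCOC)c3OCOC)[C@@H](C)CC[C@]12C | intermediate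
21 | dictyoceratin A, methyl 3-{[(1R,2S,4aS,8aS)-1,2,4a-trimethyl-5-methylidenedecahydronaphthalen-1-yl]methyl}-4,5-dihydroxybenzoate | C=C1CCC[C@H]2[C@](C)(Cc3cc(C(=O)OC)cc(O)c3O)[C@@H](C)CC[C@]12C | target

## Step count and risks

Total step count: 12. Longest linear sequence: 11 steps (steps 1–4, then 6–12).

Steps most likely to fail:

**Step 11 (key step).** Hydrogen transfer from the stannane may reach the C4 vinyl radical before ring closure, the new bond may form on the β-face of C5, or hydrogen delivery to C10 may be unselective. The fallback replaces the vinyl radical by an acyl radical and installs the methylene afterwards. It sets out from 14. Negishi coupling of 14 with [3-(1,3-dioxolan-2-yl)propyl]zinc bromide F1 (from 2-(3-bromopropyl)-1,3-dioxolane, Zn dust and LiCl in THF; Pd(OAc)2, SPhos) should give the dioxolane methyl 3-({(1R,6S)-2-[3-(1,3-dioxolan-2-yl)propyl]-1,3,6-trimethylcyclohex-2-en-1-yl}methyl)-4,5-bis(methoxymethoxy)benzoate F2. PPTS in wet acetone should release the aldehyde methyl 3-{[(1R,6S)-1,3,6-trimethyl-2-(4-oxobutyl)cyclohex-2-en-1-yl]methyl}-4,5-bis(methoxymethoxy)benzoate F3. Thiol-catalysed radical-chain hydroacylation (tert-dodecanethiol, AIBN, PhH, 80 °C) should then close ring A: the C4 acyl radical adds 6-endo to C5, and a premature hydrogen transfer only regenerates F3. Hydrogen delivery from the thiol to the α-face of C10 should give the trans-fused ketone methyl 3-{[(1R,2S,4aS,8aS)-1,2,4a-trimethyl-5-oxodecahydronaphthalen-1-yl]methyl}-4,5-bis(methoxymethoxy)benzoate F4. Wittig methylenation (Ph3PCH3Br, KOt-Bu, toluene, 90 °C) comes back to the route at 20.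

**Step 9.** Transmetalation and reductive elimination at the triflate carbon beside quaternary C9 may be slow, so that β-hydride elimination of the alkylpalladium intermediate takes over. The fallback reverses the polarity of the coupling. It sets out from 14. Miyaura borylation (bis(pinacolato)diboron, PdCl2(PPh3)2, PPh3, KOPh, toluene, 50 °C) should give the alkenyl boronate methyl 3-{[(1R,6S)-1,3,6-trimethyl-2-(4,4,5,5-tetramethyl-1,3,2-dioxaborolan-2-yl)cyclohex-2-en-1-yl]methyl}-4,5-bis(methoxymethoxy)benzoate F5. Alkyl–alkenyl Suzuki–Miyaura coupling of F5 with iodide 15 (Pd(OAc)2, P(t-Bu)2Me, K3PO4·H2O, dioxane) comes back to the route at 17.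

**Step 12.** Acid-promoted migration of the exocyclic double bond into ring A, or oxidation of the catechol as it is set free, may erode the last step. The fallback changes the protecting group before the sensitive alkene exists. It sets out from 18. HCl in MeOH at 40 °C should give the catechol methyl 3-{[(1R,6S)-1,3,6-trimethyl-2-(pent-4-yn-1-yl)cyclohex-2-en-1-yl]methyl}-4,5-dihydroxybenzoate F6. TBSCl and imidazole in DMF should give the bis-silyl ether methyl 3-{[(1R,6S)-1,3,6-trimethyl-2-(pent-4-yn-1-yl)cyclohex-2-en-1-yl]methyl}-4,5-bis[(tert-butyldimethylsilyl)oxy]benzoate F7. The conditions of step 11 should lead through the vinylstannane methyl 3-({(1R,2S,4aS,8aS)-1,2,4a-trimethyl-5-[(tributylstannyl)methylidene]decahydronaphthalen-1-yl}methyl)-4,5-bis[(tert-butyldimethylsilyl)oxy]benzoate F8, which is not isolated, to methyl 3-{[(1R,2S,4aS,8aS)-1,2,4a-trimethyl-5-methylidenedecahydronaphthalen-1-yl]methyl}-4,5-bis[(tert-butyldimethylsilyl)oxy]benzoate F9. Fluoride (TBAF buffered with AcOH, THF, 0 °C) comes back to the route at 21.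

Further compounds
F1 | step 11 | [3-(1,3-dioxolan-2-yl)propyl]zinc bromide | Br[Zn]CCCC1OCCO1
F2 | step 11 | methyl 3-({(1R,6S)-2-[3-(1,3-dioxolan-2-yl)propyl]-1,3,6-trimethylcyclohex-2-en-1-yl}methyl)-4,5-bis(methoxymethoxy)benzoate | CC1=C(CCCC2OCCO2)[C@](C)(Cc2cc(C(=O)OC)cc(OCOC)c2OCOC)[C@@H](C)CC1
F3 | step 11 | methyl 3-{[(1R,6S)-1,3,6-trimethyl-2-(4-oxobutyl)cyclohex-2-en-1-yl]methyl}-4,5-bis(methoxymethoxy)benzoate | CC1=C(CCCC=O)[C@](C)(Cc2cc(C(=O)OC)cc(OCOC)c2OCOC)[C@@H](C)CC1
F4 | step 11 | methyl 3-{[(1R,2S,4aS,8aS)-1,2,4a-trimethyl-5-oxodecahydronaphthalen-1-yl]methyl}-4,5-bis(methoxymethoxy)benzoate | O=C1CCC[C@H]2[C@](C)(Cc3cc(C(=O)OC)cc(OCOC)c3OCOC)[C@@H](C)CC[C@]12C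
F5 | step 9 | methyl 3-{[(1R,6S)-1,3,6-trimethyl-2-(4,4,5,5-tetramethyl-1,3,2-dioxaborolan-2-yl)cyclohex-2-en-1-yl]methyl}-4,5-bis(methoxymethoxy)benzoate | CC1=C(B2OC(C)(C)C(C)(C)O2)[C@](C)(Cc2cc(C(=O)OC)cc(OCOC)c2OCOC)[C@@H](C)CC1
F6 | step 12 | methyl 3-{[(1R,6S)-1,3,6-trimethyl-2-(pent-4-yn-1-yl)cyclohex-2-en-1-yl]methyl}-4,5-dihydroxybenzoate | CC1=C(CCCC#C)[C@](C)(Cc2cc(C(=O)OC)cc(O)c2O)[C@@H](C)CC1
F7 | step 12 | methyl 3-{[(1R,6S)-1,3,6-trimethyl-2-(pent-4-yn-1-yl)cyclohex-2-en-1-yl]methyl}-4,5-bis[(tert-butyldimethylsilyl)oxy]benzoate | CC1=C(CCCC#C)[C@](C)(Cc2cc(C(=O)OC)cc(O[Si](C)(C)C(C)(C)C)c2O[Si](C)(C)C(C)(C)C)[C@@H](C)CC1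
F8 | step 12 | methyl 3-({(1R,2S,4aS,8aS)-1,2,4a-trimethyl-5-[(tributylstannyl)methylidene]decahydronaphthalen-1-yl}methyl)-4,5-bis[(tert-butyldimethylsilyl)oxy]benzoate | CCCC[Sn](CCCC)(CCCC)C=C1CCC[C@H]2[C@](C)(Cc3cc(C(=O)OC)cc(O[Si](C)(C)C(C)(C)C)c3O[Si](C)(C)C(C)(C)C)[C@@H](C)CC[C@]12C
F9 | step 12 | methyl 3-{[(1R,2S,4aS,8aS)-1,2,4a-trimethyl-5-methylidenedecahydronaphthalen-1-yl]methyl}-4,5-bis[(tert-butyldimethylsilyl)oxy]benzoate | C=C1CCC[C@H]2[C@](C)(Cc3cc(C(=O)OC)cc(O[Si](C)(C)C(C)(C)C)c3O[Si](C)(C)C(C)(C)C)[C@@H](C)CC[C@]12C
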